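**Strategy.** Eudesmane numbering is used. The quaternary C10 of the target carries three oxygenated carbons (C1, C9, C14) and is thus the central carbon of a triacylmethane, while C3–C4(C15)–C5 of ring A is a masked 2-methyl-enal. Everything rests on one amine-catalysed Michael/aldol-condensation cascade of an achiral, acyclic triketo ester enal: C10 adds to C5 (ring B closes; C5 and the quaternary C10 are set), then the acetyl carbon C2 condenses with the aldehyde carbon C3 (ring A closes). The precursor is made in two steps from methyl acetoacetate; C7, C9, C1 and C2 are set afterwards on the rigid trans-decalin.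

Key step: step 3

Remark on locants: ring A = C1–C5 and C10, ring B = C5–C10, C14 on C10, C15 on C4, C11–C13 = isopropenyl on C7; β is the face of the decalin that carries C14, α the opposite face.
Remark on tautomers: the triacylmethanes 3, 5, F1 and F2 are enol-rich; their keto forms are drawn.

Step 1
Reactants: 1 methyl acetoacetate; 2 hex-5-enoyl chloride
Product: 3 methyl 2-acetyl-3-oxooct-7-enoate
Conditions: MgCl2 (1 equiv), pyridine (2 equiv), CH2Cl2, 0 °C to rt; 1 M HCl work-up
Reagents that add atoms: none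
Why: C-acylation of the chelated magnesium enolate of a β-keto ester by an acid chloride; the more acidic triacylmethane is deprotonated as it forms, which keeps the acylation on carbon.

Step 2
Reactants: 3 methyl 2-acetyl-3-oxooct-7-enoate; 4 methacrolein (excess)
Product: 5 methyl (7E)-2-acetyl-8-methyl-3,9-dioxonon-7-enoate
Conditions: second-generation Hoveyda–Grubbs catalyst RuCl2(H2IMes)(=CH-C6H4-2-O-i-Pr) (5 mol %), CH2Cl2, 40 °C; used directly in step 3
Reagents that add atoms: none
Why: olefin cross-metathesis of a terminal alkene with methacrolein, driven by loss of ethylene, should give the trisubstituted enal with the thermodynamically preferred E geometry.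

Step 3
Reactants: 5 methyl (7E)-2-acetyl-8-methyl-3,9-dioxonon-7-enoate
Product: 8 methyl (4S,4aR,8aS)-4-methyl-1,8-dioxo-1,4,4a,5,6,7,8,8a-octahydronaphthalene-8a-carboxylate, via Michael adduct 6 (not isolated), via aldol adduct 7 (not isolated)
Conditions: 9-amino-9-deoxy-epi-quinine or 9-amino-9-deoxy-epi-quinidine (20 mol %, whichever gives 5R), CF3CO2H (40 mol %), toluene, 40 °C, then 60 °C
Reagents that add atoms: none
Why: The primary amine turns the α-branched enal into an iminium ion and the acidic, enolised triacylmethane adds through C10 to C5 (intramolecular Michael addition, 6-exo-trig, ring B); the enol of the C1 acetyl group then attacks the aldehyde carbon C3 through C2 and water is lost (aldol condensation, 6-enolexo-exo-trig, ring A); the closest known reaction type is the amine-catalysed Michael/aldol-condensation (Robinson-type) annulation of 1,3-dicarbonyl compounds with enals. C5 is set by the catalyst, which is chosen to shield the Si face of C5 so that C10 bonds to the Re face (5R). C10 is set relative to C5 in a chair transition state with the enal carbon C4 equatorial and the nucleophile reacting as the hydrogen-bonded diketone enol (O9 syn to C1), which places the acetyl group equatorial and the ester axial, trans to H5, so that ring A closes to the trans-decalin. C4 is epimerisable through the dienamine and should settle with its methyl group equatorial (4S). The step needs C- over O-alkylation (the oxa-Michael adduct forms reversibly) and condensation of the acetyl methyl group and not of C8 (the C8 aldol adduct would be a bridged bicyclo[2.2.2]octane that cannot dehydrate and reverts).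

Step 4
Reactants: 8 methyl (4S,4aR,8aS)-4-methyl-1,8-dioxo-1,4,4a,5,6,7,8,8a-octahydronaphthalene-8a-carboxylate
Product: 9 methyl 9-(tert-butyldimethylsilyloxy)-1-oxo-4βH,5αH-11,12,13-trinoreudesma-2,8-dien-14-oate
Conditions: TBSOTf (1.2 equiv), Et3N, CH2Cl2, −78 to 0 °C
Reagents that add atoms: tert-butyldimethylsilyl triflate, CC(C)(C)[Si](C)(C)OS(=O)(=O)C(F)(F)F
Why: soft enolisation and O-silylation of the C9 ketone, whose only α-hydrogens are on C8 (C10 is quaternary); the silyl enol ether masks C9 for step 5 and prepares step 7.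

Step 5
Reactants: 9 methyl 9-(tert-butyldimethylsilyloxy)-1-oxo-4βH,5αH-11,12,13-trinoreudesma-2,8-dien-14-oate
Product: 10 9-(tert-butyldimethylsilyloxy)-4βH,5αH-11,12,13-trinoreudesma-2,8-diene-1β,14-diol
Conditions: i-Bu2AlH (6 equiv), CH2Cl2, −78 to 0 °C; Rochelle salt work-up
Reagents that add atoms: none
Why: 1,2-reduction of the enone and reduction of the ester by the aluminium hydride; hydride should add to C1 from the α-face, anti to the axial ester on C10, giving the equatorial 1β-alcohol.

Step 6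
Reactants: 10 9-(tert-butyldimethylsilyloxy)-4βH,5αH-11,12,13-trinoreudesma-2,8-diene-1β,14-diol
Product: 11 9,14-bis(tert-butyldimethylsilyloxy)-4βH,5αH-11,12,13-trinoreudesma-2,8-dien-1β-ol
Conditions: TBSCl (1.1 equiv), imidazole, DMF, 0 °C
Reagents that add atoms: tert-butyldimethylsilyl chloride, CC(C)(C)[Si](C)(C)Cl
Why: selective silylation of the primary C14 hydroxyl over the secondary C1 hydroxyl, which lies next to the quaternary centre.

Step 7
Reactants: 11 9,14-bis(tert-butyldimethylsilyloxy)-4βH,5αH-11,12,13-trinoreudesma-2,8-dien-1β-ol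
Product: 12 14-(tert-butyldimethylsilyloxy)-1β-hydroxy-4βH,5αH-11,12,13-trinoreudesma-2,7-dien-9-one
Conditions: Pd(OAc)2 (1.1 equiv), MeCN, 40 °C
Reagents that add atoms: none
Why: Saegusa–Ito oxidation; the silyl enol ether gives a palladium enolate at C8 and β-hydride elimination of H7 gives the ring B enone, now the only enone in the molecule.

Step 8
Reactants: 12 14-(tert-butyldimethylsilyloxy)-1β-hydroxy-4βH,5αH-11,12,13-trinoreudesma-2,7-dien-9-one
Product: 13 14-(tert-butyldimethylsilyloxy)-1β-hydroxy-4βH,5αH,7βH-eudesma-2,11-dien-9-one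
Conditions: isopropenylmagnesium bromide (3.5 equiv), CuBr·SMe2 (20 mol %), THF, −78 to −40 °C; aq. NH4Cl
Reagents that add atoms: isopropenylmagnesium bromide, C=C(C)[Mg]Br
Why: copper-catalysed conjugate addition to the cyclohexenone; axial attack on C7 from the α-face (syn to the axial H5, away from the axial C14 group) should give the axial 7α-isopropenyl group, and the low temperature guards the β-alkoxy ketone against retro-aldol cleavage.

Step 9
Reactants: 13 14-(tert-butyldimethylsilyloxy)-1β-hydroxy-4βH,5αH,7βH-eudesma-2,11-dien-9-one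
Product: 14 14-(tert-butyldimethylsilyloxy)-4βH,5αH,7βH-eudesma-2,11-diene-1β,9α-diol
Conditions: Me4N[BH(OAc)3] (5 equiv), MeCN/AcOH, −20 to 0 °C
Reagents that add atoms: none
Why: hydroxyl-directed Evans–Saksena reduction; the 1β-hydroxyl, which lies on the C14 side of the C9 carbonyl plane, binds boron and delivers hydride to the β-face of C9 through a six-membered transition state, giving the axial 9α-alcohol.

Step 10
Reactants: 14 14-(tert-butyldimethylsilyloxy)-4βH,5αH,7βH-eudesma-2,11-diene-1β,9α-diol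
Product: 15 2β,3β-epoxy-14-(tert-butyldimethylsilyloxy)-4βH,5αH,7βH-eudesm-11-ene-1β,9α-diol
Conditions: VO(acac)2 (5 mol %), t-BuOOH (1.1 equiv), CH2Cl2, 0 °C
Reagents that add atoms: tert-butyl hydroperoxide, CC(C)(C)OO
Why: vanadium-catalysed hydroxyl-directed epoxidation; oxygen is delivered to the C2=C3 bond syn to the allylic 1β-hydroxyl, while the isopropenyl group, only bishomoallylic to the C9 hydroxyl, reacts far more slowly.

Step 11
Reactants: 15 2β,3β-epoxy-14-(tert-butyldimethylsilyloxy)-4βH,5αH,7βH-eudesm-11-ene-1β,9α-diol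
Product: 16 14-(tert-butyldimethylsilyloxy)-5αH,7βH-eudesma-3,11-diene-1β,2β,9α-triol
Conditions: Et2Al(TMP) (5 equiv, from LiTMP and Et2AlCl), toluene, 0 °C to rt; Rochelle salt work-up
Reagents that add atoms: none
Why: aluminium amide-promoted isomerisation of an epoxide to an allylic alcohol by syn β-elimination through a cyclic transition state; the only hydrogen cis to the epoxide oxygen on a neighbouring carbon is the axial 4β-H, so the C3–O bond opens, the oxygen stays on C2 (β) and the C3=C4 bond forms (the cis-epoxy alcohol cannot undergo Payne rearrangement).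

Step 12
Reactants: 16 14-(tert-butyldimethylsilyloxy)-5αH,7βH-eudesma-3,11-diene-1β,2β,9α-triol
Product: 17 14-(tert-butyldimethylsilyloxy)-2β,9α-dihydroxy-5αH,7βH-eudesma-3,11-dien-1β-yl 3-methylbutanoate
Conditions: 3-methylbutanoyl chloride (1.2 equiv), Ph2B(OCH2CH2NH2) (10 mol %), i-Pr2NEt, MeCN, rt
Reagents that add atoms: 3-methylbutanoyl chloride, CC(C)CC(Cl)=O
Why: borinic acid-catalysed regioselective acylation; the cis-1,2-diol binds boron as a tetracoordinate borinate and should be acylated at its equatorial oxygen (C1), leaving the axial C2 hydroxyl and the isolated axial C9 hydroxyl free.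

Step 13
Reactants: 17 14-(tert-butyldimethylsilyloxy)-2β,9α-dihydroxy-5αH,7βH-eudesma-3,11-dien-1β-yl 3-methylbutanoate
Product: 18 2β,9α-diacetoxy-14-(tert-butyldimethylsilyloxy)-5αH,7βH-eudesma-3,11-dien-1β-yl 3-methylbutanoate
Conditions: Ac2O (excess), DMAP (0.3 equiv), pyridine, rt to 40 °C
Reagents that add atoms: acetic anhydride, CC(=O)OC(C)=O
Why: DMAP-catalysed acetylation of the two remaining secondary hydroxyls; excess anhydride should make acetylation of C2–OH faster than migration of the C1 ester.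

Step 14
Reactants: 18 2β,9α-diacetoxy-14-(tert-butyldimethylsilyloxy)-5αH,7βH-eudesma-3,11-dien-1β-yl 3-methylbutanoate
Product: 19 CNP0257109.1, 2β,9α-diacetoxy-14-hydroxy-5αH,7βH-eudesma-3,11-dien-1β-yl 3-methylbutanoate, (1R,2S,5R,7S,9S,10S)
Conditions: HF·pyridine, THF/pyridine, 0 °C to rt
Reagents that add atoms: none
Why: fluoride cleavage of the primary silyl ether under buffered, weakly acidic conditions, which should leave the three esters in place and avoid acyl migration to the freed C14 hydroxyl.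

**Compound list**

1 | methyl acetoacetate (methyl 3-oxobutanoate) | CC(=O)CC(=O)OC | starting material
2 | hex-5-enoyl chloride | C=CCCCC(Cl)=O | starting material
3 | methyl 2-acetyl-3-oxooct-7-enoate | CC(=O)C(C(=O)OC)C(=O)CCCC=C | intermediate
4 | methacrolein (2-methylprop-2-enal) | C=C(C)C=O | starting material
5 | methyl (7E)-2-acetyl-8-methyl-3,9-dioxonon-7-enoate | CC(=O)C(C(=O)OC)C(=O)CCC/C=C(\C)C=O | intermediate
6 | Michael adduct, methyl (1R,6R)-1-acetyl-2-oxo-6-[(2R)-1-oxopropan-2-yl]cyclohexane-1-carboxylate | CC(=O)[C@@]1(C(=O)OC)C(=O)CCC[C@@H]1[C@@H](C)C=O | intermediate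
7 | aldol adduct, the 3-hydroxy-2,3-dihydro derivative of 8 (C3 epimers) | COC(=O)[C@@]12C(=O)CC(O)[C@H](C)[C@H]1CCCC2=O | intermediate
8 | methyl (4S,4aR,8aS)-4-methyl-1,8-dioxo-1,4,4a,5,6,7,8,8a-octahydronaphthalene-8a-carboxylate (trans-fused; 4α-methyl, 5α-H, axial β-ester) | COC(=O)[C@@]12C(=O)C=C[C@H](C)[C@H]1CCCC2=O | intermediate
9 | methyl 9-(tert-butyldimethylsilyloxy)-1-oxo-4βH,5αH-11,12,13-trinoreudesma-2,8-dien-14-oate | COC(=O)[C@@]12C(=O)C=C[C@H](C)[C@H]1CCC=C2O[Si](C)(C)C(C)(C)C | intermediate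
10 | 9-(tert-butyldimethylsilyloxy)-4βH,5αH-11,12,13-trinoreudesma-2,8-diene-1β,14-diol | OC[C@@]12[C@@H](O)C=C[C@H](C)[C@H]1CCC=C2O[Si](C)(C)C(C)(C)C | intermediate
11 | 9,14-bis(tert-butyldimethylsilyloxy)-4βH,5αH-11,12,13-trinoreudesma-2,8-dien-1β-ol | CC(C)(C)[Si](C)(C)OC[C@@]12[C@@H](O)C=C[C@H](C)[C@H]1CCC=C2O[Si](C)(C)C(C)(C)C | intermediate
12 | 14-(tert-butyldimethylsilyloxy)-1β-hydroxy-4βH,5αH-11,12,13-trinoreudesma-2,7-dien-9-one | CC(C)(C)[Si](C)(C)OC[C@@]12[C@@H](O)C=C[C@H](C)[C@H]1CC=CC2=O | intermediate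
13 | 14-(tert-butyldimethylsilyloxy)-1β-hydroxy-4βH,5αH,7βH-eudesma-2,11-dien-9-one | CC(C)(C)[Si](C)(C)OC[C@@]12[C@@H](O)C=C[C@H](C)[C@H]1C[C@H](C(C)=C)CC2=O | intermediate
14 | 14-(tert-butyldimethylsilyloxy)-4βH,5αH,7βH-eudesma-2,11-diene-1β,9α-diol | CC(C)(C)[Si](C)(C)OC[C@@]12[C@@H](O)C=C[C@H](C)[C@H]1C[C@H](C(C)=C)C[C@@H]2O | intermediate
15 | 2β,3β-epoxy-14-(tert-butyldimethylsilyloxy)-4βH,5αH,7βH-eudesm-11-ene-1β,9α-diol | CC(C)(C)[Si](C)(C)OC[C@@]12[C@@H](O)[C@H]3O[C@H]3[C@H](C)[C@H]1C[C@H](C(C)=C)C[C@@H]2O | intermediate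
16 | 14-(tert-butyldimethylsilyloxy)-5αH,7βH-eudesma-3,11-diene-1β,2β,9α-triol | CC(C)(C)[Si](C)(C)OC[C@@]12[C@@H](O)[C@@H](O)C=C(C)[C@H]1C[C@H](C(C)=C)C[C@@H]2O | intermediate
17 | 14-(tert-butyldimethylsilyloxy)-2β,9α-dihydroxy-5αH,7βH-eudesma-3,11-dien-1β-yl 3-methylbutanoate | CC(C)(C)[Si](C)(C)OC[C@@]12[C@@H](OC(=O)CC(C)C)[C@@H](O)C=C(C)[C@H]1C[C@H](C(C)=C)C[C@@H]2O | intermediate
18 | 2β,9α-diacetoxy-14-(tert-butyldimethylsilyloxy)-5αH,7βH-eudesma-3,11-dien-1β-yl 3-methylbutanoate | CC(C)(C)[Si](C)(C)OC[C@@]12[C@@H](OC(=O)CC(C)C)[C@@H](OC(C)=O)C=C(C)[C@H]1C[C@H](C(C)=C)C[C@@H]2OC(C)=O | intermediate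
19 | CNP0257109.1, (1R,2S,5R,7S,9S,10S)-2,9-diacetoxy-14-hydroxyeudesma-3,11-dien-1-yl 3-methylbutanoate | C=C(C)[C@@H]1C[C@H](OC(C)=O)[C@@]2(CO)[C@H](C1)C(C)=C[C@H](OC(C)=O)[C@@H]2OC(=O)CC(C)C | target

**Total step count:** 14
**Longest linear sequence:** 14 steps (from 1 and 2 to 19)

**Steps most likely to fail**

1. Step 3. Ring-fusion control may be lost: if the keto ester enol reacts instead of the diketone enol, the ester takes the equatorial site in the Michael transition state and the cis-fused isomer forms. The fallback sets out from 2 and 4 and returns at 10; it replaces the ester by a nitrile, which cannot chelate and is small enough to sit axial. 3-Oxobutanenitrile is C-acylated with 2 (MgCl2, pyridine, CH2Cl2) to 2-acetyl-3-oxooct-7-enenitrile F1. Cross-metathesis with 4 under the conditions of step 2 gives (7E)-2-acetyl-8-methyl-3,9-dioxonon-7-enenitrile F2. The amine-catalysed cascade of step 3 should then give (4S,4aR,8aS)-4-methyl-1,8-dioxo-1,4,4a,5,6,7,8,8a-octahydronaphthalene-8a-carbonitrile F3. Silylation as in step 4 gives 9-(tert-butyldimethylsilyloxy)-1-oxo-4βH,5αH-11,12,13-trinoreudesma-2,8-diene-14-nitrile F4. i-Bu2AlH followed by aqueous acid reduces the C1 ketone and takes the nitrile to the aldehyde, 9-(tert-butyldimethylsilyloxy)-1β-hydroxy-4βH,5αH-11,12,13-trinoreudesma-2,8-dien-14-al F5, and NaBH4 in MeOH gives 10.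

2. Step 11. Abstraction of the tertiary 4β-hydrogen may be slow, so that Lewis-acid-induced opening or rearrangement of the epoxide competes. The fallback sets out from 15 and returns at 16; it replaces the syn elimination by a halohydrin and an anti elimination. MgBr2·OEt2 opens the epoxide in the trans-diaxial (Fürst–Plattner) sense to 3α-bromo-14-(tert-butyldimethylsilyloxy)-4βH,5αH,7βH-eudesm-11-ene-1β,2β,9α-triol F6. 2,2-Dimethoxypropane and pyridinium p-toluenesulfonate protect the cis-1,2-diol as the 1β,2β-O-isopropylidene acetal F7, so that the C2 oxygen cannot re-close the epoxide. DBU in hot toluene removes the axial 4β-hydrogen, anti-periplanar to the axial bromide, to give 14-(tert-butyldimethylsilyloxy)-1β,2β-isopropylidenedioxy-5αH,7βH-eudesma-3,11-dien-9α-ol F8, and aqueous acetic acid gives 16.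

3. Step 12. The acyl group may go to the axial allylic C2 hydroxyl or to both hydroxyls, because the equatorial C1 hydroxyl is neopentyl. The fallback sets out from 16 and returns at 18; it fixes the acetate first by orthoester opening. Trimethyl orthoacetate and camphorsulfonic acid give the cyclic 1β,2β-(1-methoxyethylidene) orthoester F9. Aqueous acetic acid opens it to the axial ester, 14-(tert-butyldimethylsilyloxy)-1β,9α-dihydroxy-5αH,7βH-eudesma-3,11-dien-2β-yl acetate F10. 3-Methylbutanoic anhydride with DMAP acylates the equatorial C1 hydroxyl ahead of the hindered axial C9 hydroxyl to give 2β-acetoxy-14-(tert-butyldimethylsilyloxy)-9α-hydroxy-5αH,7βH-eudesma-3,11-dien-1β-yl 3-methylbutanoate F11, and the conditions of step 13 give 18.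

**Further compounds**

F1 | step 3 | 2-acetyl-3-oxooct-7-enenitrile | CC(=O)C(C#N)C(=O)CCCC=C
F2 | step 3 | (7E)-2-acetyl-8-methyl-3,9-dioxonon-7-enenitrile | CC(=O)C(C#N)C(=O)CCC/C=C(\C)C=O
F3 | step 3 | (4S,4aR,8aS)-4-methyl-1,8-dioxo-1,4,4a,5,6,7,8,8a-octahydronaphthalene-8a-carbonitrile | N#C[C@@]12C(=O)C=C[C@H](C)[C@H]1CCCC2=O
F4 | step 3 | 9-(tert-butyldimethylsilyloxy)-1-oxo-4βH,5αH-11,12,13-trinoreudesma-2,8-diene-14-nitrile | N#C[C@@]12C(=O)C=C[C@H](C)[C@H]1CCC=C2O[Si](C)(C)C(C)(C)C
F5 | step 3 | 9-(tert-butyldimethylsilyloxy)-1β-hydroxy-4βH,5αH-11,12,13-trinoreudesma-2,8-dien-14-al | O=C[C@@]12[C@@H](O)C=C[C@H](C)[C@H]1CCC=C2O[Si](C)(C)C(C)(C)C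
F6 | step 11 | 3α-bromo-14-(tert-butyldimethylsilyloxy)-4βH,5αH,7βH-eudesm-11-ene-1β,2β,9α-triol | CC(C)(C)[Si](C)(C)OC[C@@]12[C@@H](O)[C@@H](O)[C@H](Br)[C@H](C)[C@H]1C[C@H](C(C)=C)C[C@@H]2O
F7 | step 11 | 3α-bromo-14-(tert-butyldimethylsilyloxy)-1β,2β-isopropylidenedioxy-4βH,5αH,7βH-eudesm-11-en-9α-ol | CC(C)(C)[Si](C)(C)OC[C@@]12[C@H]3OC(C)(C)O[C@H]3[C@H](Br)[C@H](C)[C@H]1C[C@H](C(C)=C)C[C@@H]2O
F8 | step 11 | 14-(tert-butyldimethylsilyloxy)-1β,2β-isopropylidenedioxy-5αH,7βH-eudesma-3,11-dien-9α-ol | CC(C)(C)[Si](C)(C)OC[C@@]12[C@H]3OC(C)(C)O[C@H]3C=C(C)[C@H]1C[C@H](C(C)=C)C[C@@H]2O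
F9 | step 12 | 14-(tert-butyldimethylsilyloxy)-1β,2β-(1-methoxyethylidenedioxy)-5αH,7βH-eudesma-3,11-dien-9α-ol (orthoester epimers) | CC(C)(C)[Si](C)(C)OC[C@@]12[C@H]3OC(C)(OC)O[C@H]3C=C(C)[C@H]1C[C@H](C(C)=C)C[C@@H]2O
F10 | step 12 | 14-(tert-butyldimethylsilyloxy)-1β,9α-dihydroxy-5αH,7βH-eudesma-3,11-dien-2β-yl acetate | CC(C)(C)[Si](C)(C)OC[C@@]12[C@@H](O)[C@@H](OC(C)=O)C=C(C)[C@H]1C[C@H](C(C)=C)C[C@@H]2O
F11 | step 12 | 2β-acetoxy-14-(tert-butyldimethylsilyloxy)-9α-hydroxy-5αH,7βH-eudesma-3,11-dien-1β-yl 3-methylbutanoate | CC(C)(C)[Si](C)(C)OC[C@@]12[C@@H](OC(=O)CC(C)C)[C@@H](OC(C)=O)C=C(C)[C@H]1C[C@H](C(C)=C)C[C@@H]2O
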